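The γ-lactone (O1, C2=O, C3, C4, C5) is closed last at its C4–C5 bond. The chloromethyl ester of an (R)-2-benzyl-2-hydroxy-4-arylbut-3-enoic acid is converted into an acyloxymethyl radical (C5, carried on O1) that adds 5-exo-trig to styrene carbon C4; the benzylic radical at C7 is then reduced. One operation thus forms the oxolan-2-one ring and the C4 stereocentre under control of the preset quaternary carbinol C3. The step exploits that C4 lies between the O–CH2 carbon C5 and the benzylic carbon C7 of its arylmethyl group, so that a C4=C7 styrene is a regiochemically unambiguous radical acceptor. C3 is set earlier by dioxolanone alkylation (self-regeneration of stereocentres).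

Key step: step 8

Remark: Ar = 4-(benzyloxy)-3-methoxyphenyl throughout.
Assumption: in step 2 the (R)-configured diphosphine is taken to deliver the (R)-hydroxy acid; if the sense of induction is the opposite, the antipodal ligand is used and nothing else changes.

Step 1
Reactants: 1 4-(benzyloxy)-3-methoxybenzaldehyde; 2 pyruvic acid
Product: 3 (E)-4-Ar-2-oxobut-3-enoic acid
Conditions: KOH (2 equiv), MeOH/H2O, 0 °C → rt; then 1 M HCl
Reagents that add atoms: none
Why: Claisen–Schmidt (crossed aldol) condensation of the non-enolisable aldehyde with the pyruvate enolate, followed by E1cB dehydration, should give the conjugated (E)-enone acid, whose potassium salt precipitates and is thereby kept from reacting further.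

Step 2
Reactants: 3 (E)-4-Ar-2-oxobut-3-enoic acid
Product: 4 (2R,3E)-4-Ar-2-hydroxybut-3-enoic acid
Conditions: H2 (20 bar), [RuCl(benzene)((R)-SunPhos)]Cl (1 mol %), THF, 70 °C
Reagents that add atoms: none
Why: Asymmetric hydrogenation of the α-keto acid carbonyl by a chiral ruthenium–diphosphine catalyst, to which the substrate binds through carboxylate and ketone so that hydride reaches one enantiotopic face (setting C2 as R), is a known reaction of 4-aryl-2-oxobut-3-enoic acids that leaves the conjugated C=C and the benzyl ether intact.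

Step 3
Reactants: 4 (2R,3E)-4-Ar-2-hydroxybut-3-enoic acid
Product: 6 (2R,5R)-2-tert-butyl-5-[(E)-2-Ar-ethenyl]-1,3-dioxolan-4-one, via bis-silyl derivative 5 (not isolated)
Conditions: Me3SiCl (2.2 equiv), Et3N (2.3 equiv), CH2Cl2, 0 °C → rt, salts filtered off; then t-BuCHO (1.5 equiv), Me3SiOTf (5 mol %), CH2Cl2, −78 °C
Reagents that add atoms: pivalaldehyde, CC(C)(C)C=O
Why: Silyl-transfer acetalisation (Me3SiOTf-catalysed condensation of the bis-silyl derivative with pivalaldehyde) should give the 2,5-cis dioxolanone under kinetic control, the existing C5 centre setting the acetal carbon as R, while the absence of Brønsted acid spares the ionisable allylic C–O bond.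

Step 4
Reactants: 7 [4-(benzyloxy)-3-methoxyphenyl]methanol
Product: 8 1-(benzyloxy)-4-(bromomethyl)-2-methoxybenzene
Conditions: PBr3 (0.4 equiv), Et2O, 0 °C; used freshly prepared
Reagents that add atoms: phosphorus tribromide, BrP(Br)Br
Why: Bromination of the electron-rich benzylic alcohol with PBr3 proceeds by SN2 displacement of a phosphite leaving group by bromide under conditions that leave the aryl benzyl ether untouched.

Step 5
Reactants: 6 (2R,5R)-2-tert-butyl-5-[(E)-2-Ar-ethenyl]-1,3-dioxolan-4-one; 8 1-(benzyloxy)-4-(bromomethyl)-2-methoxybenzene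
Product: 10 (2R,5R)-5-(Ar-methyl)-2-tert-butyl-5-[(E)-2-Ar-ethenyl]-1,3-dioxolan-4-one, via lithium dienolate 9 (not isolated)
Conditions: LiN(SiMe3)2 (1.1 equiv), THF, −78 °C; then 8 (1.3 equiv), THF/DMPU, −78 → −40 °C
Reagents that add atoms: none
Why: Enolate alkylation with self-regeneration of the stereocentre: the planar lithium dienolate should react with the benzylic bromide at its α-carbon (attack at the aryl-bearing γ-carbon is hindered) on the face opposite the tert-butyl group, which sets the quaternary carbon as R with the new benzyl group trans to tert-butyl.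

Step 6
Reactants: 10 (2R,5R)-5-(Ar-methyl)-2-tert-butyl-5-[(E)-2-Ar-ethenyl]-1,3-dioxolan-4-one
Product: 11 (2R,3E)-2-(Ar-methyl)-4-Ar-2-hydroxybut-3-enoic acid
Conditions: LiOH (3 equiv), THF/MeOH/H2O, rt; then 1 M HCl to pH 2–3
Reagents that add atoms: lithium hydroxide, [Li+].[OH-]
Why: Saponification of the dioxolanone (acyl–oxygen cleavage by hydroxide, then collapse of the hemiacetal with loss of pivalaldehyde) should release the tertiary α-hydroxy acid without touching the quaternary stereocentre, which cannot epimerise.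

Step 7
Reactants: 11 (2R,3E)-2-(Ar-methyl)-4-Ar-2-hydroxybut-3-enoic acid
Product: 12 chloromethyl (2R,3E)-2-(Ar-methyl)-4-Ar-2-hydroxybut-3-enoate
Conditions: ClCH2OSO2Cl (1.2 equiv), NaHCO3 (4 equiv), Bu4NHSO4 (10 mol %), CH2Cl2/H2O, 0 °C → rt
Reagents that add atoms: chloromethyl chlorosulfate, ClCOS(=O)(=O)Cl
Why: Phase-transfer O-alkylation of the carboxylate (SN2 at the methylene of chloromethyl chlorosulfate with chlorosulfate as the leaving group) should give the chloromethyl ester, the tertiary hydroxyl being inert under bicarbonate conditions.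

Step 8
Reactants: 12 chloromethyl (2R,3E)-2-(Ar-methyl)-4-Ar-2-hydroxybut-3-enoate
Product: 16 (3R,4R)-3,4-bis(Ar-methyl)-3-hydroxyoxolan-2-one, via iodomethyl ester 13 (not isolated), via acyloxymethyl radical 14 (not isolated), via benzylic radical 15 (not isolated)
Conditions: NaI (1.5 equiv), acetone, rt, dark, then filtration and solvent exchange; Bu3SnH (1.3 equiv) + AIBN (0.2 equiv) by syringe pump over 8 h into a 0.005 M solution in PhH, reflux
Reagents that add atoms: none
Why: Finkelstein exchange gives iodomethyl ester 13, from which Bu3Sn• abstracts iodine; the acyloxymethyl radical 14 (future C5 on O1) adds to C4 of the C4=C7 styrene, and the benzylic radical 15 takes hydrogen from Bu3SnH to carry the chain. The closest known reaction type is the tin hydride-mediated 5-exo cyclisation of acyloxymethyl radicals from halomethyl but-3-enoates to γ-butyrolactones. The oxolan-2-one ring is closed 5-exo-trig through the C4–C5 bond, because 6-endo attack at C7 would forfeit benzylic stabilisation. The new stereocentre C4 is controlled by the quaternary carbinol C3 (1,2-induction): in the envelope-like transition state the larger benzyl group on C3 should lie pseudo-equatorial and the small free hydroxyl pseudo-axial, so C7 ends trans to the C3 benzyl group and (3R) gives (4R). The step needs ring closure to outrun hydrogen transfer to 14, since the ester must first reach its s-cis rotamer; this is secured by the activated styrene acceptor, the fully substituted C3 (gem-disubstituent effect), and high dilution with slow stannane addition at reflux.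

Step 9
Reactants: 16 (3R,4R)-3,4-bis(Ar-methyl)-3-hydroxyoxolan-2-one
Product: 17 (+)-nortrachelogenin
Conditions: H2 (1 atm), Pd/C (10 wt %), EtOAc/EtOH, rt
Reagents that add atoms: none
Why: Hydrogenolysis of the two aryl benzyl ethers over palladium on carbon should be selective because the lactone, the non-benzylic tertiary alcohol and both stereocentres (C3 quaternary, C4 not epimerisable under neutral conditions) are inert to it.

Compound list
1 | 4-(benzyloxy)-3-methoxybenzaldehyde (O-benzylvanillin) | O=Cc1ccc(OCc2ccccc2)c(OC)c1 | starting material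
2 | pyruvic acid | CC(=O)C(=O)O | starting material
3 | (E)-4-[4-(benzyloxy)-3-methoxyphenyl]-2-oxobut-3-enoic acid | OC(=O)C(=O)/C=C/c1ccc(OCc2ccccc2)c(OC)c1 | intermediate
4 | (2R,3E)-4-[4-(benzyloxy)-3-methoxyphenyl]-2-hydroxybut-3-enoic acid | OC(=O)[C@H](O)/C=C/c1ccc(OCc2ccccc2)c(OC)c1 | intermediate
5 | trimethylsilyl (2R,3E)-4-[4-(benzyloxy)-3-methoxyphenyl]-2-(trimethylsilyloxy)but-3-enoate | C[Si](C)(C)OC(=O)[C@H](O[Si](C)(C)C)/C=C/c1ccc(OCc2ccccc2)c(OC)c1 | intermediate (not isolated)
6 | (2R,5R)-2-tert-butyl-5-{(E)-2-[4-(benzyloxy)-3-methoxyphenyl]ethenyl}-1,3-dioxolan-4-one (cis) | CC(C)(C)[C@@H]1O[C@H](/C=C/c2ccc(OCc3ccccc3)c(OC)c2)C(=O)O1 | intermediate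
7 | [4-(benzyloxy)-3-methoxyphenyl]methanol | OCc1ccc(OCc2ccccc2)c(OC)c1 | starting material
8 | 1-(benzyloxy)-4-(bromomethyl)-2-methoxybenzene | BrCc1ccc(OCc2ccccc2)c(OC)c1 | intermediate
9 | lithium (2R)-2-tert-butyl-5-{(E)-2-[4-(benzyloxy)-3-methoxyphenyl]ethenyl}-1,3-dioxol-4-olate (dienolate) | CC(C)(C)[C@@H]1OC(/C=C/c2ccc(OCc3ccccc3)c(OC)c2)=C([O-])O1.[Li+] | intermediate (not isolated)
10 | (2R,5R)-5-{[4-(benzyloxy)-3-methoxyphenyl]methyl}-2-tert-butyl-5-{(E)-2-[4-(benzyloxy)-3-methoxyphenyl]ethenyl}-1,3-dioxolan-4-one | CC(C)(C)[C@@H]1O[C@](Cc2ccc(OCc3ccccc3)c(OC)c2)(/C=C/c2ccc(OCc3ccccc3)c(OC)c2)C(=O)O1 | intermediate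
11 | (2R,3E)-2-{[4-(benzyloxy)-3-methoxyphenyl]methyl}-4-[4-(benzyloxy)-3-methoxyphenyl]-2-hydroxybut-3-enoic acid | OC(=O)[C@@](O)(Cc1ccc(OCc2ccccc2)c(OC)c1)/C=C/c1ccc(OCc2ccccc2)c(OC)c1 | intermediate
12 | chloromethyl ester of 11 | ClCOC(=O)[C@@](O)(Cc1ccc(OCc2ccccc2)c(OC)c1)/C=C/c1ccc(OCc2ccccc2)c(OC)c1 | intermediate
13 | iodomethyl ester of 11 | ICOC(=O)[C@@](O)(Cc1ccc(OCc2ccccc2)c(OC)c1)/C=C/c1ccc(OCc2ccccc2)c(OC)c1 | intermediate (not isolated)
14 | acyloxymethyl radical derived from 13 | [CH2]OC(=O)[C@@](O)(Cc1ccc(OCc2ccccc2)c(OC)c1)/C=C/c1ccc(OCc2ccccc2)c(OC)c1 | intermediate (not isolated)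
15 | cyclised lactone carrying the benzylic radical at C7 | COc1cc([CH][C@@H]2COC(=O)[C@@]2(O)Cc2ccc(OCc3ccccc3)c(OC)c2)ccc1OCc1ccccc1 | intermediate (not isolated)
16 | (3R,4R)-3,4-bis{[4-(benzyloxy)-3-methoxyphenyl]methyl}-3-hydroxyoxolan-2-one (di-O-benzyl-nortrachelogenin) | COc1cc(C[C@@H]2COC(=O)[C@@]2(O)Cc2ccc(OCc3ccccc3)c(OC)c2)ccc1OCc1ccccc1 | intermediate
17 | (+)-nortrachelogenin, (3R,4R)-3-hydroxy-3,4-bis[(4-hydroxy-3-methoxyphenyl)methyl]oxolan-2-one | COc1cc(C[C@@H]2COC(=O)[C@@]2(O)Cc2ccc(O)c(OC)c2)ccc1O | target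

Total step count: 9. Longest linear sequence: 8 steps (steps 1, 2, 3, 5, 6, 7, 8, 9); step 4 is a one-step side branch.

Steps most likely to fail

Step 8. What may go wrong: hydrogen transfer from the stannane to the acyloxymethyl radical before the ester has rotated into the s-cis form needed for ring closure, modest facial selectivity at C4, and intramolecular O-alkylation of the tertiary hydroxyl by the iodomethyl ester. The fallback sets out from 4 and returns to the route at 16; it closes the same C4–C5 bond in a temporary silicon-containing ring and introduces the C3 benzyl group afterwards. Acid 4 is esterified (Me3SiCHN2, MeOH/PhMe, 0 °C) to methyl (2R,3E)-4-Ar-2-hydroxybut-3-enoate F1 and silylated (BrCH2SiMe2Cl, Et3N, DMAP cat., CH2Cl2, 0 °C) to the (bromomethyl)dimethylsilyl ether F2. Silicon-tethered 5-exo radical cyclisation (Bu3SnH, AIBN, PhH, 80 °C), which has no ester-rotamer handicap, should give the trans-1,2-oxasilolane F3, the ester group taking the pseudo-equatorial position opposite the new arylmethyl group. Tamao oxidation (H2O2, KF, KHCO3, THF/MeOH, rt) gives the diol ester F4, which lactonises (TsOH cat., CH2Cl2) to the cis-hydroxy lactone F5; any minor diastereomer is removed at this stage so that the configuration at C4 stays homogeneous. The dianion of F5 (LiN(SiMe3)2, 2.2 equiv, THF/DMPU, −78 → −30 °C) is alkylated with 8 on the face opposite the C4 substituent, which should give 16.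

Step 5. What may go wrong: alkylation at the γ-carbon or at oxygen of the dienolate, erosion of facial control, or fragmentation of the enolate on warming. The fallback sets out from 3 and returns at 16; the quaternary centre is made after ring closure instead of before it. Hydrogenation of 3 as in step 2 but with the antipodal catalyst gives the (2S,3E)-hydroxy acid F6, and chloromethylation as in step 7 gives the chloromethyl ester F7. Iodide exchange to the iodomethyl ester F8 and tin hydride cyclisation as in step 8 then run on a secondary carbinol, whose hydroxyl should take the pseudo-equatorial position. The trans-hydroxy lactone F9 with (4R) configuration should therefore predominate and is separated from its cis isomer. Dianion alkylation of F9 with 8 (LiN(SiMe3)2, 2.2 equiv, THF/DMPU, −78 → −30 °C) then sets C3 with the benzyl group trans to the C4 substituent and should give 16.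

Step 2. What may go wrong: incomplete enantioselection or competing reduction of the conjugated alkene. The fallback sets out from 3 and returns at 4. It is a biocatalytic reduction of the sodium salt of 3 with a D-lactate dehydrogenase (NADH in catalytic amount, recycled by formate dehydrogenase and sodium formate, aqueous buffer pH 7.5, rt). This enzyme class is known to reduce 4-aryl-2-oxobut-3-enoates to (R)-2-hydroxy acids without touching the C=C; it makes no new compound (F0).

Further compounds
F1 | step 8 | methyl (2R,3E)-4-[4-(benzyloxy)-3-methoxyphenyl]-2-hydroxybut-3-enoate | COC(=O)[C@H](O)/C=C/c1ccc(OCc2ccccc2)c(OC)c1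
F2 | step 8 | methyl (2R,3E)-4-[4-(benzyloxy)-3-methoxyphenyl]-2-{[(bromomethyl)dimethylsilyl]oxy}but-3-enoate | COC(=O)[C@H](O[Si](C)(C)CBr)/C=C/c1ccc(OCc2ccccc2)c(OC)c1
F3 | step 8 | methyl (4S,5R)-4-{[4-(benzyloxy)-3-methoxyphenyl]methyl}-2,2-dimethyl-1,2-oxasilolane-5-carboxylate | COC(=O)[C@@H]1O[Si](C)(C)C[C@H]1Cc1ccc(OCc2ccccc2)c(OC)c1
F4 | step 8 | methyl (2R,3R)-4-[4-(benzyloxy)-3-methoxyphenyl]-2-hydroxy-3-(hydroxymethyl)butanoate | COC(=O)[C@H](O)[C@@H](CO)Cc1ccc(OCc2ccccc2)c(OC)c1
F5 | step 8 | (3R,4R)-4-{[4-(benzyloxy)-3-methoxyphenyl]methyl}-3-hydroxyoxolan-2-one | COc1cc(C[C@@H]2COC(=O)[C@@H]2O)ccc1OCc1ccccc1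
F6 | step 5 | (2S,3E)-4-[4-(benzyloxy)-3-methoxyphenyl]-2-hydroxybut-3-enoic acid | OC(=O)[C@@H](O)/C=C/c1ccc(OCc2ccccc2)c(OC)c1
F7 | step 5 | chloromethyl (2S,3E)-4-[4-(benzyloxy)-3-methoxyphenyl]-2-hydroxybut-3-enoate | ClCOC(=O)[C@@H](O)/C=C/c1ccc(OCc2ccccc2)c(OC)c1
F8 | step 5 | iodomethyl (2S,3E)-4-[4-(benzyloxy)-3-methoxyphenyl]-2-hydroxybut-3-enoate | ICOC(=O)[C@@H](O)/C=C/c1ccc(OCc2ccccc2)c(OC)c1
F9 | step 5 | (3S,4R)-4-{[4-(benzyloxy)-3-methoxyphenyl]methyl}-3-hydroxyoxolan-2-one | COc1cc(C[C@@H]2COC(=O)[C@H]2O)ccc1OCc1ccccc1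
F0 | step 2 | none | none
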